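**Plan**

- Retrosynthetic cuts, in order: the O7–S bond (sulfation of the one phenol unmasked from a peracetate), then O1–C2 (ring C), then C4–C4a (ring A to the three-carbon unit carrying ring B).
- Enabling feature: in ring A the oxygens on C6 and C8a (O1) are para, the C5 and C7 oxygens flank C6–O, and C4a and C8 are the remaining ring carbons. Ring A is therefore 2,6-dimethoxy-1,4-benzoquinone at the hydroquinone level, and C4a is one of its two symmetry-equivalent C–H carbons.
- Forward: ring B arrives in an arylpropynal. A photochemical acyl-radical C–H acylation of the quinone joins two electrophilic carbons (formyl C and quinone CH), and the quinone's own reduction leaves O6–H and O1–H.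
- Ring C then closes by 6-endo-dig addition of O1–H to the ynone, already at the flavone oxidation level.
- End game: global demethylation and peracetylation, 7-selective deacetylation, sulfation, deacetylation.
- Stereochemistry: none; the target has no stereocentre, axis or stereogenic double bond.

Key step: step 2

Remark: the target is achiral, so the single-enantiomer request is met trivially; the free hydrogen sulfate drawn is assumed to be liberated from its ammonium salt by cold cation exchange (H+ form) in the last work-up.

**Step 1**
Reactants: 1 4-ethynyl-1,2-dimethoxybenzene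
Product: 3 3-(3,4-dimethoxyphenyl)prop-2-ynal, via lithium (3,4-dimethoxyphenyl)acetylide 2 (not isolated)
Conditions: n-BuLi (1.05 equiv), THF, −78 °C; DMF (2 equiv), −78 → 0 °C; inverse quench into cold aq KH2PO4/MTBE
Reagents that add atoms: N,N-dimethylformamide, CN(C)C=O
Why: deprotonation of the terminal alkyne and formylation of the lithium acetylide with DMF should give the ynal, and the buffered inverse quench protonates the liberated dimethylamine before it can add to the product.

**Step 2**
Reactants: 3 3-(3,4-dimethoxyphenyl)prop-2-ynal; 4 2,6-dimethoxy-1,4-benzoquinone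
Product: 6 6-hydroxy-5,7-dimethoxy-2-(3,4-dimethoxyphenyl)-4H-chromen-4-one, via 1-(3,6-dihydroxy-2,4-dimethoxyphenyl)-3-(3,4-dimethoxyphenyl)prop-2-yn-1-one 5 (not isolated)
Conditions: 3 (2.5 equiv), 4 (1 equiv, 0.05 M), hν (427 nm LED), degassed PhCF3, 20 °C, Ar; then TfOH (0.5 equiv), 40 °C
Reagents that add atoms: none
Why: Proposed new method: visible light should excite only the n→π* band of quinone 4, whose triplet abstracts the formyl hydrogen of 3; the nucleophilic ynoyl radical (which cannot decarbonylate, as that would give an sp-carbon radical) adds to the unsubstituted C3 of 4 to give a captodative radical at C2 (α-methoxy, α-carbonyl), and hydrogen return from the semiquinone followed by enolisation gives acylhydroquinone 5, so that two electrophilic carbons are joined and the reduction of the quinone supplies O6–H and O1–H at the right oxidation level. The closest known reaction type is the photochemical acylation of 1,4-quinones with aldehydes (photo-Friedel–Crafts acylation), established for alkyl, aryl and alkenyl aldehydes but not for 2-ynals or 2,6-dialkoxyquinones. The photochemical event closes no ring; ring C is then closed in the same flask by TfOH-promoted 6-endo-dig oxa-Michael addition of the chelated ortho hydroxyl (the future O1) to the protonated ynone, whose β-carbon is made the electrophilic terminus by the 3,4-dimethoxyphenyl group, so the 5-exo (aurone) mode should be suppressed. No stereocentre is formed. The selectivities needed are C- over O-acylation, hydrogen abstraction over [2+2] addition or electron transfer at the electron-rich arylalkyne, and mono-acylation at one defined position. The twofold symmetry of 4 makes its two CH positions equivalent, captodative stabilisation favours attack at carbon, quinones are among the fastest traps for acyl radicals, and 5 is an ortho-hydroxyaryl ketone that is no longer a quinone and should shed excitation by intramolecular proton transfer instead of reacting again.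

**Step 3**
Reactants: 6 6-hydroxy-5,7-dimethoxy-2-(3,4-dimethoxyphenyl)-4H-chromen-4-one
Product: 8 2-(3,4-diacetoxyphenyl)-4-oxo-4H-chromene-5,6,7-triyl triacetate, via 6-hydroxyluteolin 7 (not isolated)
Conditions: BBr3 (10 equiv), CH2Cl2, −78 °C → rt; MeOH quench at 0 °C, evaporate; then Ac2O, pyridine, DMAP (cat.), rt
Reagents that add atoms: acetic anhydride, CC(=O)OC(C)=O
Why: exhaustive Lewis-acid ether cleavage by BBr3 (5-OMe activated by chelation to C4=O, 7-OMe by the neighbouring O6–boron ester) should give the pentaphenol, whose air-sensitive 5,6,7-trihydroxy ring is trapped at once as the pentaacetate by DMAP-catalysed acylation.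

**Step 4**
Reactants: 8 2-(3,4-diacetoxyphenyl)-4-oxo-4H-chromene-5,6,7-triyl triacetate
Product: 9 2-(3,4-diacetoxyphenyl)-7-hydroxy-4-oxo-4H-chromene-5,6-diyl diacetate
Conditions: PhSH (1.2 equiv), imidazole (0.3 equiv), NMP, 0 °C → rt
Reagents that add atoms: none
Why: imidazole-catalysed thiolysis should remove only the 7-acetate, because O7 is para to the C4a–C4=O acyl group and its phenoxide is the best leaving group of the five (chemoselective deacylation of the most activated aryl ester of a flavone peracetate), and 7-OH/6-OAc is also the thermodynamically preferred arrangement should the neighbouring acetyl migrate.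

**Step 5**
Reactants: 9 2-(3,4-diacetoxyphenyl)-7-hydroxy-4-oxo-4H-chromene-5,6-diyl diacetate
Product: 11 6-hydroxyluteolin 7-sulfate, via 5,6-diacetoxy-2-(3,4-diacetoxyphenyl)-4-oxo-4H-chromen-7-yl hydrogen sulfate 10 (not isolated)
Conditions: SO3·pyridine (4 equiv), pyridine, 25 °C; then MeOH, 0 °C; NH3 (7 M in MeOH, degassed), 0 °C, Ar; C18 chromatography; sulfonic acid resin (H+ form), 0 °C, lyophilise
Reagents that add atoms: sulfur trioxide pyridine complex, O=S(=O)([O-])[n+]1ccccc1
Why: O-sulfonation of the single free phenol with the sulfur trioxide–amine complex should give the aryl sulfate monoester, which as an anion is inert to the ammonolysis that then removes the four acetates, and since methanol destroys excess reagent before any other phenol is set free, the sulfate can only sit on O7.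

**Compound list**

1 | 4-ethynyl-1,2-dimethoxybenzene | COc1ccc(C#C)cc1OC | starting material
2 | lithium (3,4-dimethoxyphenyl)acetylide | COc1ccc(C#C[Li])cc1OC | intermediate
3 | 3-(3,4-dimethoxyphenyl)prop-2-ynal | COc1ccc(C#CC=O)cc1OC | intermediate
4 | 2,6-dimethoxy-1,4-benzoquinone | COC1=CC(=O)C=C(OC)C1=O | starting material
5 | 1-(3,6-dihydroxy-2,4-dimethoxyphenyl)-3-(3,4-dimethoxyphenyl)prop-2-yn-1-one | COc1ccc(C#CC(=O)c2c(O)cc(OC)c(O)c2OC)cc1OC | intermediate
6 | 6-hydroxy-5,7-dimethoxy-2-(3,4-dimethoxyphenyl)-4H-chromen-4-one | COc1ccc(-c2cc(=O)c3c(OC)c(O)c(OC)cc3o2)cc1OC | intermediate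
7 | 6-hydroxyluteolin (2-(3,4-dihydroxyphenyl)-5,6,7-trihydroxy-4H-chromen-4-one) | O=c1cc(-c2ccc(O)c(O)c2)oc2cc(O)c(O)c(O)c12 | intermediate
8 | 2-(3,4-diacetoxyphenyl)-4-oxo-4H-chromene-5,6,7-triyl triacetate | CC(=O)Oc1ccc(-c2cc(=O)c3c(OC(C)=O)c(OC(C)=O)c(OC(C)=O)cc3o2)cc1OC(C)=O | intermediate
9 | 2-(3,4-diacetoxyphenyl)-7-hydroxy-4-oxo-4H-chromene-5,6-diyl diacetate | CC(=O)Oc1ccc(-c2cc(=O)c3c(OC(C)=O)c(OC(C)=O)c(O)cc3o2)cc1OC(C)=O | intermediate
10 | 5,6-diacetoxy-2-(3,4-diacetoxyphenyl)-4-oxo-4H-chromen-7-yl hydrogen sulfate | CC(=O)Oc1ccc(-c2cc(=O)c3c(OC(C)=O)c(OC(C)=O)c(OS(=O)(=O)O)cc3o2)cc1OC(C)=O | intermediate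
11 | 6-hydroxyluteolin 7-sulfate (2-(3,4-dihydroxyphenyl)-5,6-dihydroxy-4-oxo-4H-chromen-7-yl hydrogen sulfate) | O=c1cc(-c2ccc(O)c(O)c2)oc2cc(OS(=O)(=O)O)c(O)c(O)c12 | target

**Step count and risks**

Total step count: 5. Longest linear sequence: 5 steps (1 → 3 → 6 → 8 → 9 → 11; quinone 4 enters at step 2).

Steps most likely to fail:

1. Step 2 (proposed new method). The excited quinone may be quenched unproductively by electron transfer from, or [2+2] cycloaddition to, the electron-rich arylalkyne, or the radical pair may collapse on oxygen, so that C–C bond formation is inefficient. The fallback is polar and uses known chemistry; it sets out from 4 and comes back at 6. Quinone 4 is reduced with Na2S2O4 (EtOAc/water) to 2,6-dimethoxybenzene-1,4-diol F1. Friedel–Crafts C-acetylation with AcOH/BF3·OEt2 at 90 °C gives 1-(3,6-dihydroxy-2,4-dimethoxyphenyl)ethan-1-one F2. Claisen–Schmidt condensation with 3,4-dimethoxybenzaldehyde (KOH, EtOH, Ar) gives (E)-1-(3,6-dihydroxy-2,4-dimethoxyphenyl)-3-(3,4-dimethoxyphenyl)prop-2-en-1-one F3. Oxidative cyclisation with catalytic I2 in DMSO at 120 °C should then give 6.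

2. Step 4. Site selectivity may be lost through competing thiolysis of the 4'-acetate, or the acetyl group may migrate from O6 to the freed O7, blurring the differentiation on which step 5 depends. The fallback abandons protecting-group differentiation; it sets out from 7 (isolated after the BBr3 stage of step 3 instead of being acetylated) and comes back at 11. The pentaphenol is monosulfated directly with tetrabutylammonium hydrogen sulfate and DCC in pyridine at 4 °C (or 1 equiv of SO3·NMe3 with 1 equiv of K2CO3 in DMF). This relies on the 7-OH, para to the C4a–C4=O acyl group, being the most acidic and first-reacting phenol, and is followed by reversed-phase separation. This fallback makes no new compound (F0).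

3. Step 5. Acetyl migration under pyridine before sulfation could place the sulfate on O6, sulfation of the acidic, flanked 7-OH could be sluggish, and the sulfate could be lost by acid-catalysed hydrolysis on conversion of the salt to the free acid. The fallback uses a protected sulfate; it sets out from 9 and comes back at 10. Phenol 9 is treated with 2,2,2-trichloroethyl chlorosulfate, Et3N and DMAP in THF to give the neutral diester 5,6-diacetoxy-2-(3,4-diacetoxyphenyl)-4-oxo-4H-chromen-7-yl 2,2,2-trichloroethyl sulfate F4. This can be purified on silica and its regiochemistry secured before going on. Reductive removal of the trichloroethyl group with Zn and HCO2NH4 in MeOH then delivers 10 as its ammonium salt, which is ammonolysed as in step 5 and isolated as the salt if the free acid proves labile.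

**Further compounds**

F1 | step 2 | 2,6-dimethoxybenzene-1,4-diol | COc1cc(O)cc(OC)c1O
F2 | step 2 | 1-(3,6-dihydroxy-2,4-dimethoxyphenyl)ethan-1-one | CC(=O)c1c(O)cc(OC)c(O)c1OC
F3 | step 2 | (E)-1-(3,6-dihydroxy-2,4-dimethoxyphenyl)-3-(3,4-dimethoxyphenyl)prop-2-en-1-one | COc1ccc(/C=C/C(=O)c2c(O)cc(OC)c(O)c2OC)cc1OC
F0 | step 4 | none | none
F4 | step 5 | 5,6-diacetoxy-2-(3,4-diacetoxyphenyl)-4-oxo-4H-chromen-7-yl 2,2,2-trichloroethyl sulfate | CC(=O)Oc1ccc(-c2cc(=O)c3c(OC(C)=O)c(OC(C)=O)c(OS(=O)(=O)OCC(Cl)(Cl)Cl)cc3o2)cc1OC(C)=O
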